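**Retrosynthetic overview** (written from the starting materials so that the numbers run upward)
1. Aromatic half: 3,5-dimethoxyphenylacetic acid 1 → alcohol 2 → ortho-bromide 3 → arylacetaldehyde 4; the bromine marks the carbon that later carries the lactone carbonyl.
2. Key disconnection C3–C1′: asymmetric carbonyl allylation (Brown allylboration) of 4, through borinate 5, gives homoallylic alcohol 6 and sets C3 as R.
3. Side chain: (S)-epichlorohydrin 7 → 8 → 9 → (S)-dec-1-en-5-ol 10 → silyl ether 11; C6′ comes from the chiral pool through two epoxide openings.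
4. Disconnection C2′–C3′: cross-metathesis of 6 with 11 gives 12; diimide saturation gives 13.
5. Rings: the benzene ring is bought; the lactone ring is the only ring made, closed late by carbonylative lactonisation 13 → 14; 8-O-demethylation (15) and desilylation give target 16.

Numbering used: lactone C1 (C=O), O2, C3, C4, C4a–C8a; side chain C1′–C11′. The target is (3R,6′S).

**Step 1**
Reactants: 1 3,5-dimethoxyphenylacetic acid
Product: 2 2-(3,5-dimethoxyphenyl)ethan-1-ol
Conditions: BH3·SMe2 (1.5 equiv), THF, 0 °C to rt; MeOH quench, aqueous work-up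
Reagents that add atoms: none
Why: Borane reduction of a carboxylic acid (via the acyloxyborane) gives the primary alcohol and leaves the aryl ethers alone.

**Step 2**
Reactants: 2 2-(3,5-dimethoxyphenyl)ethan-1-ol
Product: 3 2-(2-bromo-3,5-dimethoxyphenyl)ethan-1-ol
Conditions: NBS (1.02 equiv), MeCN, 0 °C to rt, dark
Reagents that add atoms: N-bromosuccinimide, O=C1CCC(=O)N1Br
Why: Electrophilic aromatic bromination goes ortho to the side chain and para to a methoxy group, because the position between the two methoxy groups is sterically shielded.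

**Step 3**
Reactants: 3 2-(2-bromo-3,5-dimethoxyphenyl)ethan-1-ol
Product: 4 (2-bromo-3,5-dimethoxyphenyl)acetaldehyde
Conditions: Dess–Martin periodinane (1.2 equiv), CH2Cl2, 0 °C to rt, 1 h; used crude at once
Reagents that add atoms: none
Why: Dess–Martin oxidation stops at the aldehyde under near-neutral conditions, which suits an enolisable arylacetaldehyde.

**Step 4**
Reactants: 4 (2-bromo-3,5-dimethoxyphenyl)acetaldehyde
Product: 6 (2R)-1-(2-bromo-3,5-dimethoxyphenyl)pent-4-en-2-ol, via diisopinocampheylborinate ester 5 (not isolated)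
Conditions: (+)-Ipc2BOMe [(–)-α-pinene series, 1.4 equiv], allylMgBr (1.3 equiv), Et2O, 0 °C to rt, 1 h; then 4, –78 °C, 3 h; then 3 M NaOH, 30 % H2O2, 0 °C to rt
Reagents that add atoms: allylmagnesium bromide, C=CC[Mg]Br (source of the allyl group); (+)-B-methoxydiisopinocampheylborane, COB([C@H]1C[C@H]2C[C@@H]([C@@H]1C)C2(C)C)[C@H]1C[C@H]2C[C@@H]([C@@H]1C)C2(C)C (boron and Ipc groups of 5 only)
Why: Brown asymmetric allylboration through a chair Zimmerman–Traxler transition state, in which the isopinocampheyl groups of the (–)-α-pinene series send the allyl group to the re face of the aldehyde, forms the C3–C1′ bond and the (R)-carbinol (expected 90–95 % ee, to be confirmed by Mosher analysis), and the oxidative work-up frees the alcohol.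

**Step 5**
Reactants: 7 (S)-epichlorohydrin [(2S)-2-(chloromethyl)oxirane]
Product: 8 (2S)-1-chloroheptan-2-ol
Conditions: n-BuMgBr (1.15 equiv), CuI (10 mol %), THF, –40 to –20 °C; aq. NH4Cl
Reagents that add atoms: butylmagnesium bromide, CCCC[Mg]Br
Why: Copper-catalysed Grignard opening (SN2) occurs at the unsubstituted epoxide carbon, so the stereocentre is untouched and the ee of the chiral-pool material is kept.

**Step 6**
Reactants: 8 (2S)-1-chloroheptan-2-ol
Product: 9 (2S)-2-pentyloxirane [(S)-1,2-epoxyheptane]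
Conditions: powdered NaOH (2 equiv), Et2O, rt; distilled
Reagents that add atoms: none
Why: Intramolecular Williamson etherification displaces chloride at the CH2Cl carbon, so the carbinol configuration is retained.

**Step 7**
Reactants: 9 (2S)-2-pentyloxirane
Product: 10 (5S)-dec-1-en-5-ol
Conditions: allylMgBr (1.5 equiv), CuI (10 mol %), THF, –30 to 0 °C; aq. NH4Cl
Reagents that add atoms: allylmagnesium bromide, C=CC[Mg]Br
Why: Copper-catalysed allyl Grignard opening at the terminal epoxide carbon gives the C6′ carbinol with unchanged configuration.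

**Step 8**
Reactants: 10 (5S)-dec-1-en-5-ol
Product: 11 tert-butyl{[(5S)-dec-1-en-5-yl]oxy}dimethylsilane
Conditions: TBSCl (1.2 equiv), imidazole (2.5 equiv), DMF, rt
Reagents that add atoms: tert-butyldimethylsilyl chloride, CC(C)(C)[Si](C)(C)Cl
Why: Imidazole-promoted silylation masks the side-chain hydroxyl for the carbonylation and the Lewis-acid step.

**Step 9**
Reactants: 6 (2R)-1-(2-bromo-3,5-dimethoxyphenyl)pent-4-en-2-ol; 11 tert-butyl{[(5S)-dec-1-en-5-yl]oxy}dimethylsilane (3 equiv)
Product: 12 (2R,8S)-1-(2-bromo-3,5-dimethoxyphenyl)-8-[(tert-butyldimethylsilyl)oxy]tridec-4-en-2-ol (E/Z mixture, mainly E)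
Conditions: second-generation Grubbs catalyst RuCl2(=CHPh)(PCy3)(H2IMes) (5 mol %), 1,4-benzoquinone (10 mol %), CH2Cl2, 40 °C, 16 h
Reagents that add atoms: none
Why: Olefin cross-metathesis between two unhindered monosubstituted alkenes is driven to the cross product by the excess of the cheap partner and loss of ethylene; the alkene geometry does not matter and neither stereocentre is touched.

**Step 10**
Reactants: 12 (2R,8S)-1-(2-bromo-3,5-dimethoxyphenyl)-8-[(tert-butyldimethylsilyl)oxy]tridec-4-en-2-ol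
Product: 13 (2R,8S)-1-(2-bromo-3,5-dimethoxyphenyl)-8-[(tert-butyldimethylsilyl)oxy]tridecan-2-ol
Conditions: TsNHNH2 (10 equiv), NaOAc (12 equiv), DME/H2O 1:1, 85 °C, 8 h
Reagents that add atoms: none
Why: Diimide reduction transfers H2 to the C=C in a concerted way and, unlike hydrogenation over palladium, leaves the aryl bromide and the silyl ether intact.

**Step 11**
Reactants: 13 (2R,8S)-1-(2-bromo-3,5-dimethoxyphenyl)-8-[(tert-butyldimethylsilyl)oxy]tridecan-2-ol
Product: 14 (3R)-3-{(6S)-6-[(tert-butyldimethylsilyl)oxy]undecyl}-6,8-dimethoxy-3,4-dihydro-1H-isochromen-1-one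
Conditions: Pd(OAc)2 (5 mol %), Xantphos (6 mol %), CO (1 atm), Et3N (3 equiv), toluene, 100 °C
Reagents that add atoms: carbon monoxide, [C-]#[O+]
Why: Palladium-catalysed carbonylative lactonisation (oxidative addition to zerovalent palladium, CO insertion, capture of the acylpalladium by the C3 hydroxyl) closes the six-membered lactone with retention at C3, because the C3–O bond is never broken.

**Step 12**
Reactants: 14 (3R)-3-{(6S)-6-[(tert-butyldimethylsilyl)oxy]undecyl}-6,8-dimethoxy-3,4-dihydro-1H-isochromen-1-one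
Product: 15 (3R)-3-{(6S)-6-[(tert-butyldimethylsilyl)oxy]undecyl}-8-hydroxy-6-methoxy-3,4-dihydro-1H-isochromen-1-one
Conditions: BCl3 (1 M in CH2Cl2, 2 equiv), CH2Cl2, –78 °C, then –20 °C, 1 h; MeOH/aq. NaHCO3 quench at –78 °C
Reagents that add atoms: none
Why: Chelation-controlled demethylation, in which BCl3 bound between the lactone carbonyl and the peri methoxy group cleaves only that ether, leaves the 6-OMe and the lactone alone; any material that loses the silyl group here is already the target.

**Step 13**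
Reactants: 15 (3R)-3-{(6S)-6-[(tert-butyldimethylsilyl)oxy]undecyl}-8-hydroxy-6-methoxy-3,4-dihydro-1H-isochromen-1-one
Product: 16 (3R)-8-hydroxy-3-[(6S)-6-hydroxyundecyl]-6-methoxy-3,4-dihydro-1H-isochromen-1-one
Conditions: HF·pyridine, THF/pyridine, 0 °C to rt, 12 h
Reagents that add atoms: none
Why: Fluoride-mediated desilylation under mildly acidic conditions frees the C6′ alcohol without opening the lactone or touching either stereocentre.

**Compound list**
1 | 3,5-dimethoxyphenylacetic acid | COc1cc(CC(=O)O)cc(OC)c1 | starting material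
2 | 2-(3,5-dimethoxyphenyl)ethan-1-ol | COc1cc(CCO)cc(OC)c1 | intermediate
3 | 2-(2-bromo-3,5-dimethoxyphenyl)ethan-1-ol | COc1cc(OC)c(Br)c(CCO)c1 | intermediate
4 | (2-bromo-3,5-dimethoxyphenyl)acetaldehyde | COc1cc(OC)c(Br)c(CC=O)c1 | intermediate
5 | (2R)-1-(2-bromo-3,5-dimethoxyphenyl)pent-4-en-2-yl diisopinocampheylborinate, (–)-α-pinene series | C=CC[C@@H](OB([C@H]1C[C@H]2C[C@@H]([C@@H]1C)C2(C)C)[C@H]1C[C@H]2C[C@@H]([C@@H]1C)C2(C)C)Cc1cc(OC)cc(OC)c1Br | intermediate (not isolated)
6 | (2R)-1-(2-bromo-3,5-dimethoxyphenyl)pent-4-en-2-ol | C=CC[C@@H](O)Cc1cc(OC)cc(OC)c1Br | intermediate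
7 | (S)-epichlorohydrin | ClC[C@@H]1CO1 | starting material
8 | (2S)-1-chloroheptan-2-ol | CCCCC[C@H](O)CCl | intermediate
9 | (2S)-2-pentyloxirane | CCCCC[C@H]1CO1 | intermediate
10 | (5S)-dec-1-en-5-ol | CCCCC[C@H](O)CCC=C | intermediate
11 | tert-butyl{[(5S)-dec-1-en-5-yl]oxy}dimethylsilane | CCCCC[C@H](O[Si](C)(C)C(C)(C)C)CCC=C | intermediate
12 | (2R,8S)-1-(2-bromo-3,5-dimethoxyphenyl)-8-[(tert-butyldimethylsilyl)oxy]tridec-4-en-2-ol, E/Z mixture | CCCCC[C@H](O[Si](C)(C)C(C)(C)C)CCC=CC[C@@H](O)Cc1cc(OC)cc(OC)c1Br | intermediate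
13 | (2R,8S)-1-(2-bromo-3,5-dimethoxyphenyl)-8-[(tert-butyldimethylsilyl)oxy]tridecan-2-ol | CCCCC[C@H](O[Si](C)(C)C(C)(C)C)CCCCC[C@@H](O)Cc1cc(OC)cc(OC)c1Br | intermediate
14 | (3R)-3-{(6S)-6-[(tert-butyldimethylsilyl)oxy]undecyl}-6,8-dimethoxy-3,4-dihydro-1H-isochromen-1-one | CCCCC[C@H](O[Si](C)(C)C(C)(C)C)CCCCC[C@@H]1Cc2cc(OC)cc(OC)c2C(=O)O1 | intermediate
15 | (3R)-3-{(6S)-6-[(tert-butyldimethylsilyl)oxy]undecyl}-8-hydroxy-6-methoxy-3,4-dihydro-1H-isochromen-1-one | CCCCC[C@H](O[Si](C)(C)C(C)(C)C)CCCCC[C@@H]1Cc2cc(OC)cc(O)c2C(=O)O1 | intermediate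
16 | (3R)-8-hydroxy-3-[(6S)-6-hydroxyundecyl]-6-methoxy-3,4-dihydro-1H-isochromen-1-one | CCCCC[C@H](O)CCCCC[C@@H]1Cc2cc(OC)cc(O)c2C(=O)O1 | target

**Step count**
Total: 13 steps. Longest linear sequence: 9 steps (Steps 1–4 and 9–13; the side-chain arm, Steps 5–8 and 9–13, is also 9).

**Three steps most likely to fail**

Step 4. Aldehyde 4 enolises and self-condenses easily, and allylboration of arylacetaldehydes usually gives 90–95 % ee, which limits the diastereomeric purity of the final product. The fallback sets out from alcohol 3 and comes back at 6 without ever accumulating 4. It is an iridium-catalysed transfer-hydrogenative allylation of the alcohol (Krische type): [Ir(cod)Cl]2 (2.5 mol %), (R)-BINAP (5 mol %), 4-chloro-3-nitrobenzoic acid (10 mol %), Cs2CO3 (20 mol %), allyl acetate, THF, 100 °C. The catalyst dehydrogenates 3 in the flask and a chiral π-allyliridium species adds to the transient aldehyde. The ligand hand is my best assignment for the (R)-carbinol and would be checked by Mosher analysis against material from Step 4. This fallback makes no new compound (F0).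

Step 9. The cross-metathesis is statistical; homodimers and some double-bond migration next to the free hydroxyl can lower the yield. The fallback sets out from 11 and 6 and comes back at 12 (as its Z isomer) by a Wittig union.
- Side chain: ozonolysis of 11 with NaBH4 work-up (O3, CH2Cl2/MeOH, –78 °C) gives (4S)-4-[(tert-butyldimethylsilyl)oxy]nonan-1-ol F1. I2, PPh3 and imidazole give tert-butyl{[(4S)-1-iodononan-4-yl]oxy}dimethylsilane F2. PPh3 in MeCN at 80 °C gives {(4S)-4-[(tert-butyldimethylsilyl)oxy]nonyl}triphenylphosphonium iodide F3.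
- Aromatic half: TESCl and imidazole convert 6 into {[(2R)-1-(2-bromo-3,5-dimethoxyphenyl)pent-4-en-2-yl]oxy}triethylsilane F4. OsO4 (cat.), NaIO4 and 2,6-lutidine in dioxane/H2O cleave the alkene to (3S)-4-(2-bromo-3,5-dimethoxyphenyl)-3-[(triethylsilyl)oxy]butanal F5.
- Union: the ylide from F3 and NaN(SiMe3)2 (THF, –78 °C) adds to F5 and gives {[(2R,4Z,8S)-1-(2-bromo-3,5-dimethoxyphenyl)-8-[(tert-butyldimethylsilyl)oxy]tridec-4-en-2-yl]oxy}triethylsilane F6. PPTS in MeOH at 0 °C removes only the triethylsilyl group and gives 12.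

Step 11. The bromide is electron-rich and flanked by two ortho substituents, so oxidative addition may be slow and protodebromination may compete. The fallback sets out from 13 and comes back at 14 by halogen–lithium exchange and carboxylation. n-BuLi (3 equiv, THF, –78 °C) deprotonates the hydroxyl and exchanges the bromine; CO2 and acidic work-up give 2-{(2R,8S)-8-[(tert-butyldimethylsilyl)oxy]-2-hydroxytridecyl}-4,6-dimethoxybenzoic acid F7. PPTS (cat.) in toluene at 60 °C lactonises F7 to 14.

**Further compounds**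
F0 | step 4 | none | none
F1 | step 9 | (4S)-4-[(tert-butyldimethylsilyl)oxy]nonan-1-ol | CCCCC[C@H](O[Si](C)(C)C(C)(C)C)CCCO
F2 | step 9 | tert-butyl{[(4S)-1-iodononan-4-yl]oxy}dimethylsilane | CCCCC[C@H](O[Si](C)(C)C(C)(C)C)CCCI
F3 | step 9 | {(4S)-4-[(tert-butyldimethylsilyl)oxy]nonyl}triphenylphosphonium iodide | CCCCC[C@H](O[Si](C)(C)C(C)(C)C)CCC[P+](c1ccccc1)(c1ccccc1)c1ccccc1.[I-]
F4 | step 9 | {[(2R)-1-(2-bromo-3,5-dimethoxyphenyl)pent-4-en-2-yl]oxy}triethylsilane | C=CC[C@@H](O[Si](CC)(CC)CC)Cc1cc(OC)cc(OC)c1Br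
F5 | step 9 | (3S)-4-(2-bromo-3,5-dimethoxyphenyl)-3-[(triethylsilyl)oxy]butanal | O=CC[C@@H](O[Si](CC)(CC)CC)Cc1cc(OC)cc(OC)c1Br
F6 | step 9 | {[(2R,4Z,8S)-1-(2-bromo-3,5-dimethoxyphenyl)-8-[(tert-butyldimethylsilyl)oxy]tridec-4-en-2-yl]oxy}triethylsilane | CCCCC[C@H](O[Si](C)(C)C(C)(C)C)CC/C=C\C[C@@H](O[Si](CC)(CC)CC)Cc1cc(OC)cc(OC)c1Br
F7 | step 11 | 2-{(2R,8S)-8-[(tert-butyldimethylsilyl)oxy]-2-hydroxytridecyl}-4,6-dimethoxybenzoic acid | CCCCC[C@H](O[Si](C)(C)C(C)(C)C)CCCCC[C@@H](O)Cc1cc(OC)cc(OC)c1C(=O)O
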